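The cyclohexane ring is closed last, at C2–C3 (target numbering: C1 = CMeBr, C2 = CH‑chlorovinyl, C4 = CHBr, C5 = CMeCl). Opened there, the cis C4–Br/C5–Cl pair is the anti BrCl adduct of an (E)‑allylic alcohol and is set on the open chain by catalytic enantioselective bromochlorination. In the key step the C4 bromine, β to C3, expels a C3 triflate; the (E)‑C1=C2 alkene opens the resulting C3/C4 bromonium ion at C3 through a chair and bromide caps C1. One operation forms the ring, C2 and the tertiary C1–Br centre, relayed from C4. The precursor is an acyclic bromochloro dienyl triflate.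

Key step: step 6

Remark: atom numbers in the text are the IUPAC locants of 11 (C1 = C(CH3)Br, C2 = CH–chloroethenyl, C3 = CH2, C4 = CHBr, C5 = C(CH3)Cl, C6 = CH2); the sense of induction in step 5 is assumed to be selectable through the ligand enantiomer.

Step 1
Reactants: 1 isoprene
Product: 2 (2E)-4-bromo-3-methylbut-2-en-1-yl acetate
Conditions: NBS, AcOH, 10 °C to rt; fractional distillation to remove the Z isomer and the 1,2-adduct
Reagents that add atoms: N-bromosuccinimide O=C1CCC(=O)N1Br; acetic acid CC(=O)O
Why: Conjugate (1,4) bromoacetoxylation of a 1,3-diene, in which Br+ adds to the CH2 terminus of the more substituted alkene and acetate captures the allyl cation at its primary end, should give the thermodynamically preferred E allylic bromide.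

Step 2
Reactants: 2 (2E)-4-bromo-3-methylbut-2-en-1-yl acetate; 3 ethynyltrimethylsilane
Product: 4 (2E)-3-methyl-6-(trimethylsilyl)hex-2-en-5-yn-1-yl acetate
Conditions: CuI (10 mol %), Bu4NI (10 mol %), K2CO3, DMF, rt
Reagents that add atoms: none
Why: Copper-catalysed coupling of a terminal alkyne with a primary allylic bromide (copper acetylide SN2 displacement) should give the skipped enyne with the E alkene intact, the acetate and the C–Si bond being inert under these conditions.

Step 3
Reactants: 4 (2E)-3-methyl-6-(trimethylsilyl)hex-2-en-5-yn-1-yl acetate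
Product: 5 (2E)-3-methylhex-2-en-5-yn-1-ol
Conditions: K2CO3 (0.2 equiv), MeOH, 0 °C, short reaction time
Reagents that add atoms: none
Why: Methanolysis (transesterification of the acetate and protodesilylation of the alkynylsilane) should unmask both ends in one operation, with low temperature and substoichiometric base chosen to suppress propargyl–allenyl isomerisation of the 1,4-enyne.

Step 4
Reactants: 5 (2E)-3-methylhex-2-en-5-yn-1-ol; 6 (E)-1,2-dichloroethene
Product: 8 (2E,5E,7E)-8-chloro-3,5-dimethylocta-2,5,7-trien-1-ol, via alkenylalane 7 (not isolated)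
Conditions: Me3Al (3 equiv), Cp2ZrCl2 (0.3 equiv), CH2Cl2, 0 °C to rt; then ZnCl2, Pd(PPh3)4 (5 mol %), 6 (5 equiv), THF, rt; Rochelle salt work-up
Reagents that add atoms: trimethylaluminium C[Al](C)C
Why: Negishi zirconium-catalysed carboalumination adds CH3 and Al syn across the terminal alkyne with CH3 on the internal carbon, and Pd-catalysed Negishi cross-coupling of the alkenylalane with excess (E)-1,2-dichloroethene should replace Al by the E-chlorovinyl group with retention at both alkenes.

Step 5
Reactants: 8 (2E,5E,7E)-8-chloro-3,5-dimethylocta-2,5,7-trien-1-ol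
Product: 9 (2S,3R,5E,7E)-2-bromo-3,8-dichloro-3,5-dimethylocta-5,7-dien-1-ol
Conditions: NBS (1.1 equiv), ClTi(OiPr)3 (1.1 equiv), chiral tridentate Schiff-base ligand (salicylaldimine of an amino alcohol, 20 mol %), hexanes, −20 °C
Reagents that add atoms: N-bromosuccinimide O=C1CCC(=O)N1Br; chlorotitanium triisopropoxide CC(C)O[Ti](Cl)(OC(C)C)OC(C)C
Why: Catalytic enantioselective bromochlorination of an allylic alcohol (titanium-alkoxide-directed) should deliver Br+ to one face of the E alkene and titanium-bound chloride anti to the tertiary carbon, setting C2 and C3 of 9 (C4 and C5 of 11) together, while alkoxide direction should leave the remote chlorodiene untouched.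

Step 6
Reactants: 9 (2S,3R,5E,7E)-2-bromo-3,8-dichloro-3,5-dimethylocta-5,7-dien-1-ol
Product: 11 (1R,2S,4S,5R)-1,4-dibromo-5-chloro-2-[(E)-2-chloroethenyl]-1,5-dimethylcyclohexane, via triflate 10 (not isolated)
Conditions: Tf2O (1.1 equiv), 2,6-di-tert-butyl-4-methylpyridine (1.5 equiv), CH2Cl2, −78 °C; then TMSBr (3 equiv), 0.01 M, −78 to −20 °C; cold NaHCO3 quench
Reagents that add atoms: bromotrimethylsilane C[Si](C)(C)Br (Br at C1 of 11); trifluoromethanesulfonic anhydride O=S(=O)(OS(=O)(=O)C(F)(F)F)C(F)(F)F (triflyl group of 10 only)
Why: Proposed new method: triflation of the primary alcohol gives 10, whose C4 bromine displaces the C3 triflate anchimerically to a configurationally defined C3/C4 bromonium ion; the (5E) alkene of the chain (future C1=C2) opens this ion at the primary carbon C3 through a chair transition state, and the tertiary C1 cation takes bromide from TMSBr, a donor too weakly nucleophilic to attack the triflate or the bromonium ion itself. The closest known reaction types are the bromonium-initiated cation–olefin (polyene) cyclisation, the stereospecific generation of bromonium ions from enantiopure β-bromo alcohol derivatives and the halosilane-terminated Prins cyclisation. The cyclohexane is closed in the 6-endo mode by the C2–C3 bond. C4 and C5 come unchanged from 9, with Br returning to C4 equatorial (antiperiplanar to the new bond), which forces C5–Cl axial; C2 is set by the E alkene geometry (chlorovinyl trans to C6, hence equatorial) and C1 by anti addition across C1=C2 (Br equatorial, methyl axial, the axial face also being screened by the syn-axial C5–Cl), so all four centres follow from one chair. The step needs attack through C2 of the chlorodiene at C3 of the bromonium ion: this pairing gives the tertiary cation in a six-membered chair, whereas attack through C1 would need a strained 5-endo opening and C4 is neopentyl-like and deactivated by the adjacent C–Cl. Low temperature, dilution, excess TMSBr and the hindered pyridine buffer are meant to make bromide capture outrun 1,2-hydride shift from C2, proton loss and bromonium transfer between molecules.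

Compound list
1 | isoprene (2-methylbuta-1,3-diene) | C=CC(C)=C | starting material
2 | (2E)-4-bromo-3-methylbut-2-en-1-yl acetate | CC(=O)OC/C=C(\C)CBr | intermediate
3 | ethynyltrimethylsilane | C#C[Si](C)(C)C | starting material
4 | (2E)-3-methyl-6-(trimethylsilyl)hex-2-en-5-yn-1-yl acetate | CC(=O)OC/C=C(\C)CC#C[Si](C)(C)C | intermediate
5 | (2E)-3-methylhex-2-en-5-yn-1-ol | OC/C=C(\C)CC#C | intermediate
6 | (E)-1,2-dichloroethene | Cl/C=C/Cl | starting material
7 | dimethylaluminium (2E,5E)-6-(dimethylalumanyl)-3,5-dimethylhexa-2,5-dien-1-olate (alkenylalane) | C[Al](C)OC/C=C(\C)C/C(C)=C/[Al](C)C | intermediate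
8 | (2E,5E,7E)-8-chloro-3,5-dimethylocta-2,5,7-trien-1-ol | OC/C=C(\C)C/C(C)=C/C=C/Cl | intermediate
9 | (2S,3R,5E,7E)-2-bromo-3,8-dichloro-3,5-dimethylocta-5,7-dien-1-ol | OC[C@H](Br)[C@](C)(Cl)C/C(C)=C/C=C/Cl | intermediate
10 | (2S,3R,5E,7E)-2-bromo-3,8-dichloro-3,5-dimethylocta-5,7-dien-1-yl trifluoromethanesulfonate (triflate) | FC(F)(F)S(=O)(=O)OC[C@H](Br)[C@](C)(Cl)C/C(C)=C/C=C/Cl | intermediate
11 | (1R,2S,4S,5R)-1,4-dibromo-5-chloro-2-[(E)-2-chloroethenyl]-1,5-dimethylcyclohexane | C[C@@]1(Cl)C[C@@](C)(Br)[C@H](/C=C/Cl)C[C@@H]1Br | target

Total step count: 6. Longest linear sequence: 6 steps (1 to 11).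

Steps most likely to fail

Step 6 (Proposed new method). The bromonium ion may be captured at C3 by bromide instead of by the alkene, giving the open-chain 1,2-dibromide. The C1 cation may also shift hydride from C2 or lose a proton before bromide arrives, or the chlorodiene may react through C1. The fallback uses known chemistry, sets out from 9 and comes back at 11; it separates ring closure from C–Br bond formation. Alcohol 9 is converted into (2S,3R,5E,7E)-2-bromo-3,8-dichloro-3,5-dimethylocta-5,7-dien-1-yl 4-nitrobenzenesulfonate F1 (NsCl, pyridine, CH2Cl2, 0 °C). Solvolysis of F1 in buffered aqueous hexafluoroisopropanol (2,6-lutidine, 0 °C to rt), the classical sulfonate solvolysis with π-participation, should close the same C2–C3 bond with water as terminator and give (1R,2S,4S,5R)-4-bromo-5-chloro-2-[(E)-2-chloroethenyl]-1,5-dimethylcyclohexan-1-ol F2. TMSBr in CH2Cl2 at −20 °C should then replace the tertiary hydroxyl by bromide (SN1), entering on the equatorial face because the axial face of C1 is screened by the syn-axial C5–Cl, to give 11.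

Step 5. Enantiofacial and regiochemical control by the titanium–ligand complex may erode on this substrate, and the chlorodiene may compete for Br+. The fallback sets out from 8 and comes back at 9; it replaces asymmetric catalysis by resolution. Ligand-free, titanium-directed bromochlorination (NBS, ClTi(OiPr)3, hexanes, −20 °C) should give the racemic anti adduct, that is 9 together with (2R,3S,5E,7E)-2-bromo-3,8-dichloro-3,5-dimethylocta-5,7-dien-1-ol F3. The two are separated by preparative chromatography on a chiral stationary phase under neutral conditions, because base would close the bromohydrin to an epoxide, and 9 rejoins the route.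

Step 4. The Pd coupling of the alkenylalane with the dichloroalkene may be sluggish, or may run on to double coupling and protodealumination. The fallback sets out from 5 and comes back at 8; it reverses the polarity of the coupling. The same carboalumination is quenched with iodine to give the isolable (2E,5E)-6-iodo-3,5-dimethylhexa-2,5-dien-1-ol F4. Stille coupling of F4 with excess (E)-1,2-bis(tributylstannyl)ethene (Pd2dba3, AsPh3, NMP, rt) should give (2E,5E,7E)-3,5-dimethyl-8-(tributylstannyl)octa-2,5,7-trien-1-ol F5. Chlorodestannylation of F5 with CuCl2 in THF, with retention of alkene geometry, should give 8.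

Further compounds
F1 | step 6 | (2S,3R,5E,7E)-2-bromo-3,8-dichloro-3,5-dimethylocta-5,7-dien-1-yl 4-nitrobenzenesulfonate | [O-][N+](=O)c1ccc(cc1)S(=O)(=O)OC[C@H](Br)[C@](C)(Cl)C/C(C)=C/C=C/Cl
F2 | step 6 | (1R,2S,4S,5R)-4-bromo-5-chloro-2-[(E)-2-chloroethenyl]-1,5-dimethylcyclohexan-1-ol | C[C@@]1(Cl)C[C@@](C)(O)[C@H](/C=C/Cl)C[C@@H]1Br
F3 | step 5 | (2R,3S,5E,7E)-2-bromo-3,8-dichloro-3,5-dimethylocta-5,7-dien-1-ol | OC[C@@H](Br)[C@@](C)(Cl)C/C(C)=C/C=C/Cl
F4 | step 4 | (2E,5E)-6-iodo-3,5-dimethylhexa-2,5-dien-1-ol | OC/C=C(\C)C/C(C)=C/I
F5 | step 4 | (2E,5E,7E)-3,5-dimethyl-8-(tributylstannyl)octa-2,5,7-trien-1-ol | OC/C=C(\C)C/C(C)=C/C=C/[Sn](CCCC)(CCCC)CCCC
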